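Percent of the substrate charged is the unit of this problem, and it turns the balance of substrate into a plain sum: substrate, target and whatever else forms add up to 100.

| flask | substrate | temperature | remark | time |
|---|---|---|---|---|
| violet | 0.80 M | 110 °C | run made earlier |  |
| delta | 0.40 M | 110 °C |  | 6.0 h |
| zeta | 0.40 M | 130 °C |  | 6.0 h |
| theta | 0.40 M | 70 °C |  | 6.0 h |
| alpha | 0.40 M | 90 °C |  | 6.0 h |

- violet (time / min: target / %): 15.0: 30.7; 30.0: 28.8; 50.0: 26.1; 60.0: 24.6; 80.0: 22.1; 90.0: 21.2; 120: 18.5

(standard deviation of a reading: 0.5 percentage points)

1. which flask leads in amount of target, in percent of the substrate charged ("all alike" within 1.5 percentage points) (delta / zeta / theta / alpha / all alike)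
2. how much target is there at the end, in percent of the substrate charged: delta
3. how much target is there at the end, in percent of the substrate charged: zeta
4. how much target is there at the end, in percent of the substrate charged: theta
5. how much target is there at the end, in percent of the substrate charged: alpha

- the analysis behind the earlier runs scatters by 0.5 percentage points, standard deviation
- the earlier runs do not show what temperature does; that part of a forecast is a guess
- a reading or a percentage of target counts all its forms, free or not

In the violet run, target falls from the first reading on, and the bench rule treats such a fall like a capacitor discharge, with a fixed fraction lost per unit time (pseudo-first-order):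

τ = (120 min − 15.0 min) / ln(30.7% / 18.5%) = 3.46 h

This τ is the fall time, the time in which c_target shrinks by a factor e. Run back to time zero, the violet readings extrapolate to 33.0%. Yet the balance already shows 69.3% of the violet charge as something other than target at the first reading.

Applied honestly to delta, assuming the same start, the rule gives:

y = 33.0% · exp(−6.0 h / 3.46 h) = 5.81%

The border of the rule is a ratio. Violet was charged 2.00 times as strongly as delta, and τ carries over between charges only if the fraction lost per unit time ignores concentration. If the loss needs two molecules to meet, τ stretches by that ratio:

τ' = 6.91 h, y = 13.9%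

The violet run, at its one charge, does not test this ratio, so this reckoning leaves both figures open for delta, and the upper one parts from the forecast.

The forecast gave 6% for delta, 0.4% for zeta, 29% for theta and 23% for alpha, with theta in the lead: “The coolest flask probably leads.”

The flask that leads is alpha, at 28.8%, with theta at 22.5%, delta at 16.0% and zeta at 3.99%.

    substrate ⇌ target (K = 2.65, k = 3.51 × 10⁻⁴ /s, Ea = 110 kJ/mol, ΔH = −17.0 kJ/mol)
    target ⇌ isomer of the product (K = 1.03, k = 3.28 × 10⁻⁴ /s, Ea = 123 kJ/mol, ΔH = −27.0 kJ/mol)
    substrate → decomposition product (k = 2.29 × 10⁻⁷ /s, Ea = 128 kJ/mol)
    crystals ⇌ target, rate k4*(cs4 - [target]) while solid is left; crystals form when [target] > cs4 (solubility = 0.270 M, k = 0.00755 /s)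
    isomer of the product ⇌ substrate (k = 1.60 × 10⁻⁴ /s, Ea = 104 kJ/mol)
    2 substrate → homo dimer (k = 5.14 × 10⁻⁴ /M/s, Ea = 75.0 kJ/mol)
    (constants at 90 °C)

At the end of delta, the homo dimer holds 65.1% of the substrate charged. Read between 3.00 h and 6.00 h, target in delta has a fall time of 8.40 h, longer even than the stretched τ'. Read between the same times, target in zeta, hotter than violet but at the lower charge, has a fall time of 4.73 h, longer than the 3.46 h of violet.

The readings were generated by integration with made-up constants, and the scatter is random.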